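**Retrosynthetic overview**
1. The C11 ketone comes from a last-step allylic C–H oxidation. The C9=C10 alkene comes from dehydration of a C10 tertiary alcohol.
2. The C6–CH3 bond comes from exchanging an alkoxide for methyl, with retention, on a spiro peroxyketal (peroxycarbenium ion, AlMe3).
3. The 1,2-dioxane comes from H2O2 addition to a cyclic enol ether, then 6-exo peroxy-Michael closure onto the (E)-2-methylenoate. C6, C3 and C2 are set by relay from C9/C10.
4. The carbocycle and a dihydropyran are closed together in one enantioselective, proton-initiated, ketone-terminated bicyclisation of an acyclic trienone.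
5. The trienone comes from (E)-geranylacetone and methyl γ-bromotiglate. Ring order: cyclohexane and pyran together, then the dioxane, then the pyran is opened.

Assumption: locants follow the target. C1 is the ester C=O, C3 and C6 are the dioxane carbons, and C9–C14 are the carbocycle (C9 bears the chain, C10 the vinyl CH3, C11 the ketone, C14 the gem-dimethyl).
Assumption: 1 and 2 are bought as pure E isomers (2 is otherwise one step from methyl tiglate and NBS). The catalyst enantiomer in step 2 is the one that gives (4aS,8aS)-5.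

**Step 1**
Reactants: 1 (E)-geranylacetone; 2 methyl (2E)-4-bromo-2-methylbut-2-enoate
Product: 4 methyl (2E,9E)-2,10,14-trimethyl-6-oxopentadeca-2,9,13-trienoate, via lithium enolate 3 (not isolated)
Conditions: LDA, THF, −78 °C; then 2, DMPU, −78 → −20 °C
Reagents that add atoms: none
Why: Kinetic deprotonation of the methyl ketone at CH3 gives the terminal enolate, which displaces the primary allylic bromide (SN2 enolate alkylation); the α-methyl group of 2 slows competing Michael addition and no stereocentre is formed.

**Step 2**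
Reactants: 4 methyl (2E,9E)-2,10,14-trimethyl-6-oxopentadeca-2,9,13-trienoate
Product: 5 methyl (2E)-2-methyl-5-[(4aS,8aS)-5,5,8a-trimethyl-4a,5,6,7,8,8a-hexahydro-4H-chromen-2-yl]pent-2-enoate
Conditions: confined chiral IDPi Brønsted acid (5 mol %), (CF3)3COH, 0 °C; Et3N quench
Reagents that add atoms: none
Why: Proposed new method: the chiral acid protonates C13=C14 of the chair-folded chain, the E-C9=C10 alkene adds anti (giving the trans fusion), the C6 ketone oxygen captures the C10 cation and the oxocarbenium ion loses a proton, so the cyclohexane and the dihydropyran close in one Stork–Eschenmoser cation–olefin bicyclisation that fixes C9 (S) and C10 (S) under catalyst control; the closest known reactions are the racemic acid and cyclase-mediated cyclisation of geranylacetone to the same bicyclic enol ether and the IDPi-catalysed homofarnesol-to-ambrox polyene cyclisation.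

**Step 3**
Reactants: 5 methyl (2E)-2-methyl-5-[(4aS,8aS)-5,5,8a-trimethyl-4a,5,6,7,8,8a-hexahydro-4H-chromen-2-yl]pent-2-enoate
Product: 7 methyl (2R)-2-[(2R,4aS,6'S,8aS)-5,5,8a-trimethyloctahydrospiro[chromene-2,3'-[1,2]dioxan]-6'-yl]propanoate, via hydroperoxy ketal 6 (not isolated)
Conditions: H2O2 (anhydrous, Et2O), PPTS (cat.), 0 °C; then Et2NH (cat.), CF3CH2OH, rt
Reagents that add atoms: hydrogen peroxide, OO
Why: Acid-catalysed perhydrolysis of the enol ether through the ring oxocarbenium ion places OOH axial (anomeric effect, C5 chain equatorial) and so fixes C6 relative to C10, and the amine-catalysed 6-exo peroxy-Michael addition of the hydroperoxy ketal then closes the doubly anomeric spiroketal with the C3 side chain equatorial (C3 S) and protonates the enolate anti to the new C–O bond of the E-enoate (C2 R, 2,3-syn).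

**Step 4**
Reactants: 7 methyl (2R)-2-[(2R,4aS,6'S,8aS)-5,5,8a-trimethyloctahydrospiro[chromene-2,3'-[1,2]dioxan]-6'-yl]propanoate
Product: 9 methyl (2R)-2-[(3S,6R)-6-{2-[(1S,2S)-2-hydroxy-2,6,6-trimethylcyclohexyl]ethyl}-6-methyl-1,2-dioxan-3-yl]propanoate, via dimethylaluminium alkoxide 8 (not isolated)
Conditions: AlMe3 (3 equiv), CH2Cl2, −78 → −20 °C; aq. Rochelle salt
Reagents that add atoms: trimethylaluminium, C[Al](C)C
Why: Proposed new method: AlMe3 binds the more basic pyran oxygen, ionises C6–O to a cyclic peroxycarbenium ion, and the tethered aluminate returns methyl along the axial trajectory on the face the oxygen left (C3 side chain equatorial), giving net retention at C6 (R, CH3 cis to the side chain); the closest known reactions are Lewis-acid substitutions of peroxyketals through peroxycarbenium ions with π-nucleophiles and axial AlMe3 methylation of cyclic oxocarbenium ions, which peroxide-bearing trioxanes survive.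

**Step 5**
Reactants: 9 methyl (2R)-2-[(3S,6R)-6-{2-[(1S,2S)-2-hydroxy-2,6,6-trimethylcyclohexyl]ethyl}-6-methyl-1,2-dioxan-3-yl]propanoate
Product: 10 methyl (2R)-2-[(3S,6R)-6-methyl-6-[2-(2,6,6-trimethylcyclohex-1-en-1-yl)ethyl]-1,2-dioxan-3-yl]propanoate
Conditions: Burgess reagent, PhH, 50 °C
Reagents that add atoms: none
Why: Burgess dehydration (syn, ion-pair elimination of the tertiary sulfamate) takes the C9–H that lies cis to the C10 oxygen and gives the most substituted (Zaitsev) C9=C10 alkene under neutral conditions that the dialkyl peroxide and the ester tolerate; the two relay stereocentres are erased here.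

**Step 6**
Reactants: 10 methyl (2R)-2-[(3S,6R)-6-methyl-6-[2-(2,6,6-trimethylcyclohex-1-en-1-yl)ethyl]-1,2-dioxan-3-yl]propanoate
Product: 11 methyl diacarnoate A, methyl (2R)-2-[(3S,6R)-6-methyl-6-[2-(2,6,6-trimethyl-3-oxocyclohex-1-en-1-yl)ethyl]-1,2-dioxan-3-yl]propanoate
Conditions: Rh2(cap)4 (1 mol %), t-BuOOH (70 % aq.), DCE, 40 °C
Reagents that add atoms: tert-butyl hydroperoxide, CC(C)(C)OO
Why: In this radical allylic oxidation (tert-butylperoxy radical, dirhodium caprolactamate catalysis) the well-aligned ring C11–H is abstracted in preference to the neopentyl-like C8–H and the CH3, as is usual for β-cyclogeranyl rings, and C2, C3 and C6 are untouched.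

**Compound list**
1 | (E)-geranylacetone, (5E)-6,10-dimethylundeca-5,9-dien-2-one | CC(=O)CC/C=C(\C)CCC=C(C)C | starting material
2 | methyl (2E)-4-bromo-2-methylbut-2-enoate | COC(=O)/C(C)=C/CBr | starting material
3 | lithium (5E)-6,10-dimethylundeca-1,5,9-trien-2-olate | [Li+].[O-]C(=C)CC/C=C(\C)CCC=C(C)C | intermediate
4 | methyl (2E,9E)-2,10,14-trimethyl-6-oxopentadeca-2,9,13-trienoate | COC(=O)/C(C)=C/CCC(=O)CC/C=C(\C)CCC=C(C)C | intermediate
5 | methyl (2E)-2-methyl-5-[(4aS,8aS)-5,5,8a-trimethyl-4a,5,6,7,8,8a-hexahydro-4H-chromen-2-yl]pent-2-enoate (trans-fused) | COC(=O)/C(C)=C/CCC1=CC[C@H]2C(C)(C)CCC[C@]2(C)O1 | intermediate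
6 | methyl (2E)-5-[(2S,4aS,8aS)-2-hydroperoxy-5,5,8a-trimethyloctahydro-2H-chromen-2-yl]-2-methylpent-2-enoate (OOH axial, cis to 8a-CH3) | COC(=O)/C(C)=C/CC[C@]1(OO)CC[C@H]2C(C)(C)CCC[C@]2(C)O1 | intermediate
7 | methyl (2R)-2-[(2R,4aS,6'S,8aS)-5,5,8a-trimethyloctahydrospiro[chromene-2,3'-[1,2]dioxan]-6'-yl]propanoate (2R,3S,6R,9S,10S in target locants) | COC(=O)[C@H](C)[C@@H]1CC[C@@]2(CC[C@H]3C(C)(C)CCC[C@]3(C)O2)OO1 | intermediate
8 | dimethylaluminium alkoxide of 9 | COC(=O)[C@H](C)[C@@H]1CC[C@@](C)(CC[C@H]2C(C)(C)CCC[C@]2(C)O[Al](C)C)OO1 | intermediate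
9 | methyl (2R)-2-[(3S,6R)-6-{2-[(1S,2S)-2-hydroxy-2,6,6-trimethylcyclohexyl]ethyl}-6-methyl-1,2-dioxan-3-yl]propanoate | COC(=O)[C@H](C)[C@@H]1CC[C@@](C)(CC[C@H]2C(C)(C)CCC[C@]2(C)O)OO1 | intermediate
10 | methyl (2R)-2-[(3S,6R)-6-methyl-6-[2-(2,6,6-trimethylcyclohex-1-en-1-yl)ethyl]-1,2-dioxan-3-yl]propanoate | COC(=O)[C@H](C)[C@@H]1CC[C@@](C)(CCC2=C(C)CCCC2(C)C)OO1 | intermediate
11 | methyl diacarnoate A | COC(=O)[C@H](C)[C@@H]1CC[C@@](C)(CCC2=C(C)C(=O)CCC2(C)C)OO1 | target

Total step count: 6. Longest linear sequence: 6.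

**Steps most likely to fail**

Step 2. The carbonyl groups may tie up the acid, or the enantioselectivity may be low with a ketone terminator. The fallback sets out from 4 and takes the chirality from a resolution instead of the catalyst. Cyclise 4 with ClSO3H in 2-nitropropane at −78 °C, which is the racemic reaction known for geranylacetone. Then separate the racemic enol ether on a chiral stationary phase (SFC). This gives 5, where the route is rejoined, and the unwanted (4aR,8aR)-enol ether F1.

Step 4. AlMe3 may attack the O–O bond, or the tethered alkoxide may simply re-close. The fallback sets out from 7.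
- First exchange the pyran oxygen for methanol (CSA, MeOH) to give the monocyclic methoxy peroxyketal alcohol F2.
- Dehydrate F2 with Burgess reagent to the methoxy peroxyketal alkene F3.
- Only then replace OMe by CH3 (AlMe3, cat. TMSOTf, CH2Cl2, −78 °C). This ketal is untethered, so its ionisation is irreversible, and the equatorial C3 side chain still directs axial attack.

This bypasses 9 and comes back at 10.

Step 5. The dehydration may give a mixture of tetrasubstituted, trisubstituted and exocyclic alkenes. The fallback sets out from 9 and uses SOCl2/pyridine at 0 °C. Its anti-periplanar E2 requirement steers elimination of the equatorial C10 oxygen into the methyl group and gives the exocyclic alkene F4. The double bond is then moved into the tetrasubstituted position by radical hydrogen-atom-transfer isomerisation (Co(salen)Cl, cat. PhSiH3, PhH, rt). This comes back at 10.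

**Further compounds**
F1 | step 2 | methyl (2E)-2-methyl-5-[(4aR,8aR)-5,5,8a-trimethyl-4a,5,6,7,8,8a-hexahydro-4H-chromen-2-yl]pent-2-enoate | COC(=O)/C(C)=C/CCC1=CC[C@@H]2C(C)(C)CCC[C@@]2(C)O1
F2 | step 4 | methyl (2R)-2-[(3S,6R)-6-{2-[(1S,2S)-2-hydroxy-2,6,6-trimethylcyclohexyl]ethyl}-6-methoxy-1,2-dioxan-3-yl]propanoate | COC(=O)[C@H](C)[C@@H]1CC[C@@](OC)(CC[C@H]2C(C)(C)CCC[C@]2(C)O)OO1
F3 | step 4 | methyl (2R)-2-[(3S,6R)-6-methoxy-6-[2-(2,6,6-trimethylcyclohex-1-en-1-yl)ethyl]-1,2-dioxan-3-yl]propanoate | COC(=O)[C@H](C)[C@@H]1CC[C@@](OC)(CCC2=C(C)CCCC2(C)C)OO1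
F4 | step 5 | methyl (2R)-2-[(3S,6R)-6-{2-[(1S)-2,2-dimethyl-6-methylidenecyclohexyl]ethyl}-6-methyl-1,2-dioxan-3-yl]propanoate | COC(=O)[C@H](C)[C@@H]1CC[C@@](C)(CC[C@H]2C(C)(C)CCCC2=C)OO1
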